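The data were generated by integration for substances that don't exist, and the scatter is random.

I decided to hold east against grey, because both stood at 40 °C and were charged alike in starting material and second substrate, and to count everything in fractions of the charge.

| setting | blue | grey | west | east | north-west |
|---|---|---|---|---|---|
| starting material | 0.20 M | 0.20 M | 0.20 M | 0.20 M | 0.20 M |
| coupling partner | 0.13 M | 0.29 M | 0.190 M | 0.190 M | 0.190 M |
| second substrate | 0.20 M | 0.20 M | 0.200 M | 0.200 M | 0.200 M |
| temperature | 5 °C | 40 °C | 70 °C | 40 °C | 10 °C |
| remark | run made earlier | run made earlier |  |  |  |
| time |  |  | 1.0 h | 1.0 h | 1.0 h |

| run | time / h | target / % | starting material / % |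
|---|---|---|---|
| blue | 2.50 | 3.9 | 94.0 |
| blue | 4.00 | 6.4 | 89.3 |
| blue | 6.00 | 8.8 | 85.2 |
| blue | 10.0 | 12.8 | 76.6 |
| blue | 15.0 | 17.1 | 67.1 |
| blue | 30.0 | 20.9 | 47.5 |
| grey | 0.833 | 23.3 | 49.0 |
| grey | 2.00 | 27.5 | 21.2 |
| grey | 3.00 | 28.0 | 11.0 |
| grey | 4.00 | 25.9 | 6.5 |
| grey | 6.00 | 25.9 | 2.3 |

(readings scatter by 0.5 percentage points)

- percentages count the starting material that a species holds: one side product counts as two
- what was read earlier has a scatter of 0.5 percentage points, one standard deviation
- reactions considered so far: starting material + coupling partner -> target; second substrate + coupling partner -> second product; starting material + second substrate -> cross product; starting material + target -> side product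

- which flask leads in amount of target, in percent of the starting material charged ("all alike" within 1.5 percentage points) (west / east / north-west / all alike)
- how much target is there at the end, in percent of the starting material charged: west
- how much target is there at the end, in percent of the starting material charged: east
- how much target is there at the end, in percent of the starting material charged: north-west

With the other reactant held, the rate of each step using coupling partner is proportional to the partner's concentration. The partner is not in excess, since east's 0.190 M stands below its 0.20 M of starting material, so these steps stay second order and their pace falls as the partner is used. Since east has 0.655 of grey's partner, its hour counts for these steps, reckoned on the charges and so as an estimate, as 0.655 h of grey. I called this the partner clock: a flask's time, times its partner charge, over grey's charge.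

From above: grey's target was still rising when it read 23.3% at 0.833 h, later than the clock value, so grey held less at 0.655 h. East should hold less again, because the steps that need no partner get 1.0 h there, longer than 0.655 h. So 23.3% was my upper bound.

From below: grey's curve bends over, so the straight line from zero to that reading gives at least 18.3% at 0.655 h. Cutting partner to 0.655 can cut the share of consumed starting material that becomes target by at most that ratio, which gave 12.0%. This was a bound by hand, since it assumed that east consumed as much as grey's line implies. I committed to the middle, 17.7%. The clock could not cross temperatures, so I reckoned neither west nor north-west.

The forecast named east, with 11% in west, 16.5% in east and 3.5% in north-west; of east it said “with less coupling partner than grey, about 16 %”. Its east figure lay inside my bracket, lower than my middle.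

    starting material + coupling partner → target (k = 6.40 × 10⁻⁴ /M/s, Ea = 56.0 kJ/mol)
    second substrate + coupling partner → second product (k = 3.50 × 10⁻⁴ /M/s, Ea = 77.0 kJ/mol)
    starting material + second substrate → cross product (k = 2.80 × 10⁻⁴ /M/s, Ea = 66.0 kJ/mol)
    starting material + target → side product (k = 0.00140 /M/s, Ea = 73.0 kJ/mol)
    (constants at 40 °C)

The flasks gave 6.38% in west, 17.1% in east and 4.13% in north-west, so east led, and east fell inside the bracket set at clock 0.655 h. A flask like east with 0.47 M of partner ran at clock 1.62 h and held 37.2%, more than grey read on either side of that time. East had not come to rest: 54.1% of its starting material and 57% of its partner remained, and target was made 1.46 times as fast as it was used. At 10.0 h, starting material stood at 2.19%, side product had grown from 16.0% to 57.9%, and target stood at 14.2%.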